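The flavonol core is cut at C3–C4 and O1–C8a of ring C. Ring A enters as 2,6-difluoro-4-methoxybenzoyl chloride: the future C5 and C8a, the two oxygen-bearing carbons ortho to the acyl-bearing C4a, are equivalent C–F carbons activated by C4=O. Ring B enters as an α-(methoxymethoxy)acetophenone with a 3-benzyl and a 4-MOM ether. In one flask, soft enolisation and C-acylation form the 1,3-diketone, and its enolate oxygen then displaces one fluoride to close ring C. The remaining C5 fluoride is later exchanged for the lone 5-hydroxyl; acid frees O3 and O4', three sulfations follow, and hydrogenolysis uncovers O3'.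

Key step: step 7

Assumption: the sulfate esters of 16 and 17 are written as free acids, as in the target SMILES; in the flask and on isolation they would be handled as ammonium or sodium salts, and a sulfonic acid resin in its proton form would give the acid form drawn.

Step 1
Reactants: 1 3',4'-dihydroxyacetophenone
Product: 2 1-[3-hydroxy-4-(methoxymethoxy)phenyl]ethan-1-one
Conditions: MOMCl (1.05 equiv), K2CO3, acetone, 0 °C to rt
Reagents that add atoms: chloromethyl methyl ether (MOMCl), COCCl
Why: The hydroxyl para to the acetyl group is the more acidic one, so a weak base forms its phenoxide preferentially and Williamson-type O-alkylation should place the MOM group on O4.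

Step 2
Reactants: 2 1-[3-hydroxy-4-(methoxymethoxy)phenyl]ethan-1-one
Product: 3 1-[3-(benzyloxy)-4-(methoxymethoxy)phenyl]ethan-1-one
Conditions: BnBr, K2CO3, DMF, rt to 50 °C
Reagents that add atoms: benzyl bromide, BrCc1ccccc1
Why: Williamson ether synthesis on the only remaining phenol; the MOM ether and the ketone are inert to carbonate and benzyl bromide.

Step 3
Reactants: 3 1-[3-(benzyloxy)-4-(methoxymethoxy)phenyl]ethan-1-one
Product: 4 ({1-[3-(benzyloxy)-4-(methoxymethoxy)phenyl]ethenyl}oxy)trimethylsilane
Conditions: LiN(SiMe3)2, THF, −78 °C; TMSCl, −78 to 0 °C; non-aqueous work-up, used at once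
Reagents that add atoms: chlorotrimethylsilane, C[Si](C)(C)Cl
Why: The methyl ketone has a single enolisable site, so deprotonation and O-silylation of the lithium enolate (silyl enol ether formation) should give one enol ether under basic conditions that leave the MOM and benzyl ethers untouched.

Step 4
Reactants: 4 ({1-[3-(benzyloxy)-4-(methoxymethoxy)phenyl]ethenyl}oxy)trimethylsilane
Product: 6 1-[3-(benzyloxy)-4-(methoxymethoxy)phenyl]-2-hydroxyethan-1-one, via α-silyloxy ketone 5 (not isolated)
Conditions: mCPBA, NaHCO3, CH2Cl2, 0 °C; then MeOH, citric acid, rt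
Reagents that add atoms: 3-chloroperoxybenzoic acid (mCPBA), OOC(=O)c1cccc(Cl)c1
Why: Rubottom oxidation: epoxidation of the electron-rich enol ether, ring opening and 1,4-silyl shift give the α-silyloxy ketone, which mild acidic methanolysis should desilylate without harming the aryl MOM ether.

Step 5
Reactants: 6 1-[3-(benzyloxy)-4-(methoxymethoxy)phenyl]-2-hydroxyethan-1-one
Product: 7 1-[3-(benzyloxy)-4-(methoxymethoxy)phenyl]-2-(methoxymethoxy)ethan-1-one
Conditions: MOMCl, iPr2NEt, CH2Cl2, 0 °C to rt
Reagents that add atoms: chloromethyl methyl ether (MOMCl), COCCl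
Why: Acetal protection of a primary alcohol by O-alkylation with MOMCl; the amine base is too weak to cause enolisation side reactions of the α-hydroxy ketone.

Step 6
Reactants: 8 2,6-difluoro-4-methoxybenzoic acid
Product: 9 2,6-difluoro-4-methoxybenzoyl chloride
Conditions: (COCl)2, DMF (cat.), CH2Cl2, 0 °C to rt; evaporate with toluene, use crude
Reagents that add atoms: oxalyl chloride, ClC(=O)C(=O)Cl
Why: Acid chloride formation through the Vilsmeier-type intermediate from DMF and oxalyl chloride gives only volatile by-products, so the crude chloride can go straight into the coupling.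

Step 7
Reactants: 7 1-[3-(benzyloxy)-4-(methoxymethoxy)phenyl]-2-(methoxymethoxy)ethan-1-one; 9 2,6-difluoro-4-methoxybenzoyl chloride
Product: 12 3'-(benzyloxy)-5-fluoro-7-methoxy-3,4'-bis(methoxymethoxy)flavone, via bromomagnesium enolate 10 (not isolated), via 1,3-diketone 11 (not isolated)
Conditions: MgBr2·OEt2, iPr2NEt, CH2Cl2, 0 °C to rt; then K2CO3, DMF, 60 °C
Reagents that add atoms: none
Why: MgBr2 chelates the carbonyl and α-MOM oxygens of 7, so that iPr2NEt can deprotonate it (soft enolisation) to the chelated Z-enolate 10, which attacks the acyl chloride 9 through carbon to form C3–C4 and diketone 11. K2CO3 in DMF then frees the diketone enolate, whose oxygen on the future C2 adds to the C–F carbon that becomes C8a; the resulting Meisenheimer adduct is stabilised by C4=O and expels fluoride to form O1–C8a. The closest known chemistry is the Claisen-type soft-enolisation synthesis of 1,3-diketones followed by intramolecular SNAr of a 2-fluorobenzoyl unit, the logic of the Grohe quinolone synthesis and of chromone syntheses from 2-fluorobenzoyl chlorides. Ring C closes by six-membered addition–elimination at an sp2 carbon, 6-endo-trig with respect to the C4a=C8a bond that relays charge to C4=O, the C–F bond being exocyclic. No stereocentre is formed, and the one at the central carbon of 11 disappears on enolisation. The step needs C- rather than O-acylation, which the magnesium chelate and the small ortho fluorines should secure, whereas the site of substitution needs no control because the two fluorines of 9 are equivalent, only the C2 oxygen can reach them, and carbonate is too weak a nucleophile to touch the second one.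

Step 8
Reactants: 12 3'-(benzyloxy)-5-fluoro-7-methoxy-3,4'-bis(methoxymethoxy)flavone
Product: 14 3'-(benzyloxy)-5-hydroxy-7-methoxy-3,4'-bis(methoxymethoxy)flavone, via sulfonylethyl ether 13 (not isolated)
Conditions: MeSO2CH2CH2OH, NaH, DMF, 0 °C to rt; AcOH quench
Reagents that add atoms: 2-(methylsulfonyl)ethanol, CS(=O)(=O)CCO
Why: Nucleophilic aromatic substitution of the C5 fluoride, activated by the ortho C4 carbonyl, by the alkoxide of 2-(methylsulfonyl)ethanol, followed by E1cB loss of methyl vinyl sulfone from ether 13, should deliver the phenol directly (hydroxide-surrogate SNAr), the 7-methoxy group being a far poorer leaving group.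

Step 9
Reactants: 14 3'-(benzyloxy)-5-hydroxy-7-methoxy-3,4'-bis(methoxymethoxy)flavone
Product: 15 3'-(benzyloxy)-3,5,4'-trihydroxy-7-methoxyflavone (3'-O-benzylrhamnetin)
Conditions: HCl, MeOH/THF, 50 °C
Reagents that add atoms: none
Why: Acid-catalysed acetal solvolysis should remove both MOM groups (from enolic O3 and phenolic O4'), while the benzyl ether, the methyl ether and the flavone core are stable to methanolic HCl.

Step 10
Reactants: 15 3'-(benzyloxy)-3,5,4'-trihydroxy-7-methoxyflavone
Product: 16 3'-(benzyloxy)-7-methoxyflavone-3,5,4'-triyl tris(hydrogen sulfate)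
Conditions: SO3·NMe3 (large excess), Et3N, MeCN, 100 °C, sealed tube, argon
Reagents that add atoms: sulfur trioxide–trimethylamine complex, C[N+](C)(C)S(=O)(=O)[O-]
Why: O-Sulfation of phenolic and enolic hydroxyls by an amine–SO3 complex; excess reagent with Et3N at elevated temperature is the established way to per-sulfate flavonoids including the hydrogen-bonded 5-OH, and since all three free hydroxyls are meant to react no selectivity is required.

Step 11
Reactants: 16 3'-(benzyloxy)-7-methoxyflavone-3,5,4'-triyl tris(hydrogen sulfate)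
Product: 17 rhamnetin 3,5,4'-tri-O-sulfate
Conditions: H2 (1 atm), Pd/C, MeOH/H2O, rt (substrate as its ammonium salt)
Reagents that add atoms: none
Why: Catalytic hydrogenolysis of the benzyl ether over palladium on carbon; aryl sulfate salts and the tetrasubstituted C2=C3 bond of the flavonol should be inert under neutral conditions at one atmosphere.

Compound list
1 | 3',4'-dihydroxyacetophenone | CC(=O)c1ccc(O)c(O)c1 | starting material
2 | 1-[3-hydroxy-4-(methoxymethoxy)phenyl]ethan-1-one | CC(=O)c1ccc(OCOC)c(O)c1 | intermediate
3 | 1-[3-(benzyloxy)-4-(methoxymethoxy)phenyl]ethan-1-one | CC(=O)c1ccc(OCOC)c(OCc2ccccc2)c1 | intermediate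
4 | ({1-[3-(benzyloxy)-4-(methoxymethoxy)phenyl]ethenyl}oxy)trimethylsilane | C=C(O[Si](C)(C)C)c1ccc(OCOC)c(OCc2ccccc2)c1 | intermediate
5 | 1-[3-(benzyloxy)-4-(methoxymethoxy)phenyl]-2-[(trimethylsilyl)oxy]ethan-1-one | C[Si](C)(C)OCC(=O)c1ccc(OCOC)c(OCc2ccccc2)c1 | intermediate (not isolated)
6 | 1-[3-(benzyloxy)-4-(methoxymethoxy)phenyl]-2-hydroxyethan-1-one | OCC(=O)c1ccc(OCOC)c(OCc2ccccc2)c1 | intermediate
7 | 1-[3-(benzyloxy)-4-(methoxymethoxy)phenyl]-2-(methoxymethoxy)ethan-1-one | COCOCC(=O)c1ccc(OCOC)c(OCc2ccccc2)c1 | intermediate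
8 | 2,6-difluoro-4-methoxybenzoic acid | COc1cc(F)c(C(=O)O)c(F)c1 | starting material
9 | 2,6-difluoro-4-methoxybenzoyl chloride | COc1cc(F)c(C(=O)Cl)c(F)c1 | intermediate
10 | bromomagnesium (Z)-1-[3-(benzyloxy)-4-(methoxymethoxy)phenyl]-2-(methoxymethoxy)ethen-1-olate | COCO/C=C(\O[Mg]Br)c1ccc(OCOC)c(OCc2ccccc2)c1 | intermediate (not isolated)
11 | 1-[3-(benzyloxy)-4-(methoxymethoxy)phenyl]-3-(2,6-difluoro-4-methoxyphenyl)-2-(methoxymethoxy)propane-1,3-dione (racemic, enolisable) | COCOC(C(=O)c1ccc(OCOC)c(OCc2ccccc2)c1)C(=O)c1c(F)cc(OC)cc1F | intermediate (not isolated)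
12 | 3'-(benzyloxy)-5-fluoro-7-methoxy-3,4'-bis(methoxymethoxy)flavone | COc1cc(F)c2c(=O)c(OCOC)c(-c3ccc(OCOC)c(OCc4ccccc4)c3)oc2c1 | intermediate
13 | 3'-(benzyloxy)-7-methoxy-3,4'-bis(methoxymethoxy)-5-[2-(methylsulfonyl)ethoxy]flavone | COc1cc(OCCS(C)(=O)=O)c2c(=O)c(OCOC)c(-c3ccc(OCOC)c(OCc4ccccc4)c3)oc2c1 | intermediate (not isolated)
14 | 3'-(benzyloxy)-5-hydroxy-7-methoxy-3,4'-bis(methoxymethoxy)flavone | COc1cc(O)c2c(=O)c(OCOC)c(-c3ccc(OCOC)c(OCc4ccccc4)c3)oc2c1 | intermediate
15 | 3'-(benzyloxy)-3,5,4'-trihydroxy-7-methoxyflavone | COc1cc(O)c2c(=O)c(O)c(-c3ccc(O)c(OCc4ccccc4)c3)oc2c1 | intermediate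
16 | 3'-(benzyloxy)-7-methoxyflavone-3,5,4'-triyl tris(hydrogen sulfate) | COc1cc(OS(=O)(=O)O)c2c(=O)c(OS(=O)(=O)O)c(-c3ccc(OS(=O)(=O)O)c(OCc4ccccc4)c3)oc2c1 | intermediate
17 | rhamnetin 3,5,4'-tri-O-sulfate | COc1cc(OS(=O)(=O)O)c2c(=O)c(OS(=O)(=O)O)c(-c3ccc(OS(=O)(=O)O)c(O)c3)oc2c1 | target

Total step count: 11. Longest linear sequence: 10 steps (steps 1–5 and 7–11 from 1; step 6 is a one-step side branch from 8).

Steps most likely to fail

1. Step 7. Acylation could occur at the enolate oxygen instead of carbon, the Lewis acid could strip a MOM acetal, or the hindered acyl chloride could react too slowly for the one-pot closure. The fallback forms the same C3–C4 bond by aldol addition and oxidation. It sets out from 7: LiN(SiMe3)2 in THF at −78 °C, then commercial 2,6-difluoro-4-methoxybenzaldehyde (COc1cc(F)c(C=O)c(F)c1), should give the aldol adduct 1-[3-(benzyloxy)-4-(methoxymethoxy)phenyl]-3-(2,6-difluoro-4-methoxyphenyl)-3-hydroxy-2-(methoxymethoxy)propan-1-one F1 as a mixture of diastereomers, both stereocentres being erased later. Dess–Martin periodinane with NaHCO3 in CH2Cl2 should oxidise it to the diketone, so the fallback comes back to the route at 11, which K2CO3 in DMF closes to 12 as in the second half of step 7.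

2. Step 10. Sulfation of the hydrogen-bonded C5 hydroxyl could stay incomplete and leave inseparable mixtures of partly sulfated salts. The fallback installs the sulfates as neutral protected diesters. It sets out from 15: 2,2,2-trichloroethyl chlorosulfate (ClS(=O)(=O)OCC(Cl)(Cl)Cl) with Et3N and DMAP in THF should give tris(2,2,2-trichloroethyl) 3'-(benzyloxy)-7-methoxyflavone-3,5,4'-triyl tris(sulfate) F2, which can be purified on silica. Reductive fragmentation with Zn dust and HCO2NH4 in MeOH at rt should then release the three sulfate monoesters, and the fallback comes back to the route at 16.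

3. Step 8. The E1cB fragmentation of the sulfonylethyl ether could stall, or the released vinyl sulfone could re-alkylate the phenoxide, so that the ether accumulates instead of the phenol. The fallback replaces the self-cleaving surrogate by a stable ether removed by palladium catalysis. It sets out from 12: allyl alcohol and NaH in DMF should give 5-(allyloxy)-3'-(benzyloxy)-7-methoxy-3,4'-bis(methoxymethoxy)flavone F3. Pd(PPh3)4, a zerovalent palladium complex, with morpholine in THF should then transfer the allyl group to the amine, and the fallback comes back to the route at 14.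

Further compounds
F1 | step 7 | 1-[3-(benzyloxy)-4-(methoxymethoxy)phenyl]-3-(2,6-difluoro-4-methoxyphenyl)-3-hydroxy-2-(methoxymethoxy)propan-1-one (diastereomer mixture, racemic) | COCOC(C(=O)c1ccc(OCOC)c(OCc2ccccc2)c1)C(O)c1c(F)cc(OC)cc1F
F2 | step 10 | tris(2,2,2-trichloroethyl) 3'-(benzyloxy)-7-methoxyflavone-3,5,4'-triyl tris(sulfate) | COc1cc(OS(=O)(=O)OCC(Cl)(Cl)Cl)c2c(=O)c(OS(=O)(=O)OCC(Cl)(Cl)Cl)c(-c3ccc(OS(=O)(=O)OCC(Cl)(Cl)Cl)c(OCc4ccccc4)c3)oc2c1
F3 | step 8 | 5-(allyloxy)-3'-(benzyloxy)-7-methoxy-3,4'-bis(methoxymethoxy)flavone | C=CCOc1cc(OC)cc2oc(-c3ccc(OCOC)c(OCc4ccccc4)c3)c(OCOC)c(=O)c12
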